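The numbers of this flask come from no measurement; the flask was simulated.

Three flasks hold the same amount of Q and differ in J, Saturday's holding less than Monday's.

| setting | Wednesday's | Saturday's | Monday's |
|---|---|---|---|
| Q | 1.0 mM | 1.0 mM | 1.0 mM |
| J | 3.00 mM | 1.50 mM | 6.00 mM |
| time | 2.0 min | 2.0 min | 2.0 min |

    Q + J → Z + G (k1 = 20 M⁻¹ s⁻¹)
    J + G ⇌ J.G, settled at all times (K2 = 1.0 × 10⁵ M⁻¹)
    J + Z → E + G (k3 = 84 M⁻¹ s⁻¹)

1. part of the Q that has reacted at the end, Wednesday's
2. part of the Q that has reacted at the end, Saturday's
3. part of the Q that has reacted at the end, Monday's
4. what raising the concentration of J from its lowest to its highest value here does to the part of the Q that has reacted (changes below 5 percentage points count as none) (no change / it rises / it falls)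

- what is said of G includes J.G
- run time (Wednesday's): 2.0 min

Two chemists argue over Saturday's flask, which holds 1.50 J for each Q. The first counts half-lives: with J as charged, Saturday's half-life of Q by step 1 alone is 0.39 min, short against the 2.0 min allowed, so on this count 5.19 half-lives pass and 2.73% of the Q stays. This is a pseudo-first-order view, with J held at its charge.

The second counts J, and I side with that reckoning. Each step uses one J and frees one G, and with Saturday's J as charged, bound G stands to free G as 150 to one, so I reckon that each G takes a further J while J stays near its charge. On that reckoning one step costs two J, and carrying a Q through to E costs 4. Saturday's flask has a cover of 37.5%, the J charged over 4 times the Q charged, which is the part of the Q that J pays for through to E on this count. Had every reacted Q stopped at Z, the same J would pay for 75.0%. So I put Saturday's reacted part between those two figures, with J as the limiting reagent. I expect it nearer the lower one, because with J as charged, Saturday's half-life of Z by step 3 alone is 0.092 min, shorter than that of Q.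

The forecast, on the second chemist's side, gives 78% for Wednesday's, 48% for Saturday's and 99.7% for Monday's, and for the trend it rises, holding that “each G released locks up one J”.

The flasks give 77.9% for Wednesday's, 47.8% for Saturday's and 99.8% for Monday's; from lowest J to highest, it rises, by 52 percentage points.

In Saturday's flask both steps ran while free J fell: at 1.00 min it stood at 6.88% of its charge, with E at 29.1%, and at 2.00 min E had reached 33.5% against a cover of 37.5%, going past it to 47.9% at 20.0 min. The half-life count belongs to Monday's flask, with a cover of 150%: the half-life of Q by step 1 at 0.113 min was 0.13 min, short against the time, and 0.25% of the Q remained beside 33.7% of the J free. A neighbour of Monday's charged with 4.0 mM of Q has a cover of 37.5% and ended with E at 36.2%.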